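Assumption: the target has no stereocentres (it is achiral), so "single enantiomer" reduces to fixing the two E‑alkenes, which are taken intact from (2E,6E)‑farnesol.

## Retrosynthetic overview

1. Disconnect the aryl–O–CH2 ether last: 4,5‑dihydroxy‑6‑methoxyphthalide (4) plus the C17 allylic alcohol (10), joined at the more acidic 5‑OH.
2. The γ‑lactone of 4 is the only ring made. It closes by intramolecular oxa‑Michael addition of a carboxylate onto an o‑quinone methide released from the phenolic Mannich base 3.
3. Mannich base 3 comes from gallic acid by borate‑controlled mono‑O‑methylation and ortho‑aminomethylation; the benzene ring is bought, not built.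
4. Alcohol 10 comes from (2E,6E)‑farnesol by terminal‑selective bromohydrin formation and radical debromination (net Markovnikov hydration), acetylation and desilylation.
5. Ring order: arene (from gallic acid), then lactone (step 3); no ring is formed after the fragment union.

## Route

**Branch A – phthalide core**

Step 1
Reactants: 1, gallic acid (3,4,5‑trihydroxybenzoic acid)
Product: 2, 3,4‑dihydroxy‑5‑methoxybenzoic acid (3‑O‑methylgallic acid)
Conditions: borax (Na2B4O7), aq. NaOH, Me2SO4, H2O, rt; then H2SO4 to pH 2
Reagents that add atoms: dimethyl sulfate, COS(=O)(=O)OC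
Why: Borate ties up two adjacent OH groups as a cyclic catechol borate, so only the remaining flanking phenoxide undergoes Williamson O‑methylation; the substrate is symmetric, so either flank gives the same product.

Step 2
Reactants: 2, 3,4‑dihydroxy‑5‑methoxybenzoic acid
Product: 3, 2‑[(dimethylamino)methyl]‑3,4‑dihydroxy‑5‑methoxybenzoic acid (isolated as the zwitterion)
Conditions: 37% aq. CH2O (1.1 eq), 40% aq. Me2NH (2.2 eq), EtOH/H2O, 0 °C → rt, N2; adjust to pH ~6
Reagents that add atoms: formaldehyde, C=O; dimethylamine, CNC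
Why: Phenolic Mannich reaction: the iminium is delivered with hydrogen‑bond assistance ortho to the free 3‑OH, and C2 is the only open position ortho to a free phenol (C6 is flanked by OMe).

Step 3
Reactants: 3, 2‑[(dimethylamino)methyl]‑3,4‑dihydroxy‑5‑methoxybenzoic acid
Product: 4, 4,5‑dihydroxy‑6‑methoxyisobenzofuran‑1(3H)‑one (4,5‑dihydroxy‑6‑methoxyphthalide)
Conditions: degassed DMF, 100–110 °C, N2 sparge (–Me2NH); then dil. HCl work‑up
Reagents that add atoms: none
Why: Thermal E1cB loss of Me2NH from the zwitterion gives an o‑quinone methide whose exocyclic CH2 is the β‑carbon of an enone; the neighbouring carboxylate adds to it in an intramolecular oxa‑Michael (1,4‑) addition that closes the γ‑lactone and restores aromaticity.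

**Branch B – side chain**

Step 4
Reactants: 5, (2E,6E)‑farnesol
Product: 6, (2E,6E)‑farnesyl tert‑butyldimethylsilyl ether
Conditions: TBSCl, imidazole, CH2Cl2, 0 °C → rt
Reagents that add atoms: TBSCl, CC(C)(C)[Si](C)(C)Cl
Why: Standard silylation of a primary allylic alcohol; it masks the only OH so the later tertiary alcohol can be acetylated alone.

Step 5
Reactants: 6, farnesyl TBS ether
Product: 7, (6E,10E)‑3‑bromo‑12‑[(tert‑butyldimethylsilyl)oxy]‑2,6,10‑trimethyldodeca‑6,10‑dien‑2‑ol (racemic at C3)
Conditions: NBS (1.1 eq), THF/H2O (3:1), 0 °C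
Reagents that add atoms: N‑bromosuccinimide, O=C1CCC(=O)N1Br; water, O
Why: van Tamelen bromohydrin formation: in aqueous medium the exposed terminal trisubstituted alkene reacts first (the 2,3‑alkene is deactivated and shielded by the allylic OTBS), and water opens the bromonium at the tertiary carbon; the new C–Br centre is racemic and is removed in step 6.

Step 6
Reactants: 7, bromohydrin
Product: 8, (6E,10E)‑12‑[(tert‑butyldimethylsilyl)oxy]‑2,6,10‑trimethyldodeca‑6,10‑dien‑2‑ol
Conditions: Bu3SnH (1.3 eq), AIBN (cat.), PhMe, 80 °C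
Reagents that add atoms: none
Why: Radical‑chain dehalogenation; the secondary radical can only cyclise onto the 6,7‑alkene in disfavoured 4‑exo/5‑endo modes, so it is simply reduced, completing a net Markovnikov hydration.

Step 7
Reactants: 8, tertiary alcohol
Product: 9, (6E,10E)‑12‑[(tert‑butyldimethylsilyl)oxy]‑2,6,10‑trimethyldodeca‑6,10‑dien‑2‑yl acetate
Conditions: Ac2O, Et3N, DMAP (0.5 eq), CH2Cl2, rt → 40 °C, 24–48 h
Reagents that add atoms: acetic anhydride, CC(=O)OC(C)=O
Why: DMAP‑catalysed acyl transfer acetylates an unhindered dimethylcarbinol; the TBS ether and alkenes are inert.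

Step 8
Reactants: 9, silyl ether acetate
Product: 10, (6E,10E)‑12‑hydroxy‑2,6,10‑trimethyldodeca‑6,10‑dien‑2‑yl acetate
Conditions: TBAF/AcOH (1:1), THF, 0 °C → rt
Reagents that add atoms: none
Why: Fluoride desilylation; buffering with AcOH keeps the medium non‑basic so the tertiary acetate survives.

**Fragment union**

Step 9
Reactants: 4, 4,5‑dihydroxy‑6‑methoxyphthalide; 10, allylic alcohol
Product: 11, Farnesylemefuranone F, (6E,10E)‑12‑[(4‑hydroxy‑6‑methoxy‑1‑oxo‑1,3‑dihydroisobenzofuran‑5‑yl)oxy]‑2,6,10‑trimethyldodeca‑6,10‑dien‑2‑yl acetate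
Conditions: PPh3 (1.1 eq), DIAD (1.1 eq, slow addition), THF, 0 °C → rt
Reagents that add atoms: none
Why: Mitsunobu etherification: the betaine deprotonates the more acidic 5‑OH (para to the lactone carbonyl; the 4‑OH is meta), and that phenoxide displaces the primary allylic oxyphosphonium by SN2, leaving both E‑alkenes, the lactone and the tertiary acetate untouched.

## Compound list

1 | gallic acid | OC(=O)c1cc(O)c(O)c(O)c1 | starting material
2 | 3,4‑dihydroxy‑5‑methoxybenzoic acid | COc1cc(cc(O)c1O)C(=O)O | intermediate
3 | 2‑[(dimethylamino)methyl]‑3,4‑dihydroxy‑5‑methoxybenzoic acid | CN(C)Cc1c(O)c(O)c(OC)cc1C(=O)O | intermediate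
4 | 4,5‑dihydroxy‑6‑methoxyisobenzofuran‑1(3H)‑one | COc1cc2C(=O)OCc2c(O)c1O | intermediate
5 | (2E,6E)‑farnesol | CC(C)=CCC/C(C)=C/CC/C(C)=C/CO | starting material
6 | (2E,6E)‑farnesyl TBS ether | CC(C)=CCC/C(C)=C/CC/C(C)=C/CO[Si](C)(C)C(C)(C)C | intermediate
7 | (6E,10E)‑3‑bromo‑12‑(TBSO)‑2,6,10‑trimethyldodeca‑6,10‑dien‑2‑ol (racemic) | CC(C)(O)C(Br)CC/C(C)=C/CC/C(C)=C/CO[Si](C)(C)C(C)(C)C | intermediate
8 | (6E,10E)‑12‑(TBSO)‑2,6,10‑trimethyldodeca‑6,10‑dien‑2‑ol | CC(C)(O)CCC/C(C)=C/CC/C(C)=C/CO[Si](C)(C)C(C)(C)C | intermediate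
9 | (6E,10E)‑12‑(TBSO)‑2,6,10‑trimethyldodeca‑6,10‑dien‑2‑yl acetate | CC(=O)OC(C)(C)CCC/C(C)=C/CC/C(C)=C/CO[Si](C)(C)C(C)(C)C | intermediate
10 | (6E,10E)‑12‑hydroxy‑2,6,10‑trimethyldodeca‑6,10‑dien‑2‑yl acetate | CC(=O)OC(C)(C)CCC/C(C)=C/CC/C(C)=C/CO | intermediate
11 | Farnesylemefuranone F | COc1cc2c(c(O)c1OC/C=C(\C)CC/C=C(\C)CCCC(C)(C)OC(C)=O)COC2=O | target

## Summary

Total steps: 9.
Longest linear sequence: 6 (steps 4 → 5 → 6 → 7 → 8 → 9); the other branch is steps 1 → 2 → 3 → 9.

Three steps most likely to fail:

1. **Step 2 (Mannich regio‑ and mono‑selectivity).** C6 is para to the 3‑OH and could compete, and the catechol is oxidation‑prone under amine conditions. Fallback: benzylate the 4‑OH of methyl 3‑O‑methylgallate, install the benzylic carbon by strictly ortho MgCl2/Et3N/paraformaldehyde formylation of the remaining free phenol, reduce with NaBH4 (the alcohol lactonises onto the ester), then remove the benzyl group with H2/Pd‑C.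
2. **Step 3 (o‑quinone methide / oxa‑Michael lactonisation).** The o‑quinone methide may oligomerise, and the hot electron‑rich hydroxy acid may degrade. Fallback: drop the quinone‑methide closure and form the lactone by acyl substitution instead, through ortho‑hydroxymethylation of 2 (CH2O, HCl/AcOH) with spontaneous lactonisation of the resulting 2‑(hydroxymethyl)benzoic acid.
3. **Step 9 (5‑OH versus 4‑OH in the Mitsunobu, and possible catechol–phosphorane formation).** Fallback: reverse the order. Convert 10 to its allylic bromide and alkylate methyl 3,4‑dihydroxy‑5‑methoxybenzoate at the para 4‑OH (Li2CO3, DMF). Then aminomethylate ortho to the single remaining OH, quaternise with MeI, and close the lactone last under mild base, so the free phenol position is fixed by construction.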